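**Crossing charge.** One mole of D costs two moles of Q, so a charge of 0.0800 M of Q can pay for at most 0.0400 M of D. I call this X charge, at which Q stands at two to one against X, the crossing charge x_c. Above it Q is the limiting reagent for D.

| setting | birch | alder | dusk | dawn | summer | noon | midnight |
|---|---|---|---|---|---|---|---|
| X | 0.0068 M | 0.088 M | 0.0060 M | 0.012 M | 0.025 M | 0.050 M | 0.10 M |
| Q | 0.080 M | 0.080 M | 0.0800 M | 0.0800 M | 0.0800 M | 0.0800 M | 0.0800 M |
| remark | run made earlier | run made earlier |  |  |  |  |  |
| time |  |  | 10 d | 10 d | 10 d | 10 d | 10 d |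

| run | time / d | D / % | X / % |
|---|---|---|---|
| birch | 1.25 | 70.4 | 5.3 |
| birch | 2.50 | 53.5 | 0.2 |
| birch | 4.00 | 34.6 | 0.5 |
| birch | 5.00 | 25.9 | 0 |
| alder | 1.25 | 30.9 | 44.8 |
| alder | 2.50 | 31.0 | 43.2 |
| alder | 4.00 | 29.4 | 41.4 |
| alder | 5.00 | 28.3 | 41.2 |

(readings scatter by 0.3 percentage points)

- percent here means X units held: one Z counts as two
- what may be going on: X + Q -> G + L; Q + G -> D + L; Q + D -> J + L; Q + J -> E + L; X + D -> Z
- "hardly changes" means that all values lie within two and a half points (for a concentration: within two and a half percent of the largest)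

- [D] at the end for dusk, dawn, summer, noon, midnight, in this order
- the shape of the row from first to last (hardly changes / rises all the way / rises, then falls / falls, then rises / falls all the way)

**Starting slope.** Birch is charged below x_c, and its X reads 5.3 % at 1.25 d. From there its D sinks from 70.4 % to 25.9 % at 5.00 d, a pseudo-first-order decay with a read constant κ = 0.267 d⁻¹. Over 10 d the surviving fraction is s = 0.0695, so I start the row of final [D] against X charge at slope s, which puts dusk near 4.17 × 10⁻⁴ M.

**The knee.** Each added X spends Q, and I take κ to thin with Q. I therefore expect the row to steepen on the way to x_c.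

**Far side.** Alder is charged above the crossing. Its D reads 31.0 % at 2.50 d, which is 0.0273 M, under the ceiling, with X still at 43.2 %. It then sinks by a read ε = 0.0365 d⁻¹, slower than κ. Carried on to 10 d, alder's D comes to 0.0208 M. So I commit to a row that rises, turns near x_c, and falls towards that level.

**The forecast.** It gives 3.600 × 10⁻⁴ M, 0.0016 M, 0.0112 M, 0.029 M and 0.0195 M, shape rises, then falls, holding that “D freezes once Q is gone”.

**The result.** The flasks give 3.61 × 10⁻⁴ M, 0.00165 M, 0.0119 M, 0.0286 M and 0.0190 M, shape rises, then falls.

    X + Q → G + L (k = 1.41 L mol⁻¹ h⁻¹)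
    Q + G → D + L (k = 4.03 L mol⁻¹ h⁻¹)
    Q + D → J + L (k = 0.206 L mol⁻¹ h⁻¹)
    Q + J → E + L (k = 1.51 L mol⁻¹ h⁻¹)
    X + D → Z (k = 0.0378 L mol⁻¹ h⁻¹)

**Past crossing.** The row turns at 0.048 M, which is 1.20 times x_c. The crossing also sorts two neighbours: summer, charged below it, ends with Q at 8.4 % of its charge, and noon, charged above it, ends with Q at 0 %. Midnight, also above it, ends with Q at 0 %. The falling level of Q is one part of why [D] in midnight stands where it does: the same run with Q held at its charge gives 0.00231 M against 0.0190 M. In dusk, charged below x_c, the falling level of Q also raises [D], as the largest single effect at most and not the main reason: the same run with Q held at its charge gives 1.42 × 10⁻⁴ M against 3.61 × 10⁻⁴ M.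

(The data are calculated with constants of no real substance, and the scatter is random.)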